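**Retrosynthetic overview**

1. Target ⇐ keto ester 28 ⇐ trans-fused octalin 20. The end game oxidises C15, acetylates O19, reduces a 3-ketone to the axial alcohol, methylates the C4 enolate for C18, and makes the 7,8-alkene with C17 from a C8 ketone via its enol triflate.
2. 20 ⇐ acyclic triene 19 by one intramolecular Diels–Alder reaction that forms C5–C10 and C3–C4. Rings A and B are closed together; no ring exists before this step.
3. Enabling feature: in ring A the oxygen on C3 sits next to C4, whose carbon C19 is oxidised. So C3(O)=C2–C1=C10 (C10 carrying the future angular methyl) is a donor diene, C19(=O)–C4=C5 is its polarity-matched dienophile, and C6–C9 of ring B are the four-carbon tether.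
4. 19 ⇐ aldehyde 14 + phosphonate 18; 14 ⇐ γ-nitro aldehyde 9 (Wittig, silyl dienol ether, nitro-Michael). C9 is set by an organocatalytic Michael addition of propanal to nitroalkene 7. C8 travels as a nitro group (masked ketone), and both C10 epimers converge on one diene.
5. 7 ⇐ geraniol, whose C1–C6 become C15, C14, C13 (with C16), C12, C11 and C9, with the (13E)-alkene already in place.

Key step: step 10

Remark: positions are given in labdane numbering. C8 of the nitro compounds and C10 of 9 and 11 are stereocentres of no consequence (both become trigonal later), so C8 is drawn without configuration.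

**Route**

Step 1
Reactants: 1 geraniol
Product: 2 geranyl tert-butyldiphenylsilyl ether
Conditions: TBDPSCl, imidazole, DMF, rt
Reagents that add atoms: tert-butyl(chloro)diphenylsilane, CC(C)(C)[Si](Cl)(c1ccccc1)c1ccccc1
Why: Imidazole-promoted silylation of the primary allylic alcohol gives a silyl ether that is inert to the bases, cuprate and hydrides used later; no stereocentre is formed.

Step 2
Reactants: 2 geranyl tert-butyldiphenylsilyl ether
Product: 4 (E)-6-(tert-butyldiphenylsilyloxy)-4-methylhex-4-enal, via epoxide 3 (not isolated)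
Conditions: mCPBA, CH2Cl2, -20 °C; then H5IO6, THF/H2O, 0 °C
Reagents that add atoms: 3-chloroperoxybenzoic acid, OOC(=O)c1cccc(Cl)c1
Why: Prilezhaev epoxidation should take the more electron-rich 6,7-alkene (the 2,3-alkene is deactivated by the allylic silyloxy group), and periodic acid cleaves the epoxide to the aldehyde and acetone without touching the (E)-alkene.

Step 3
Reactants: 4 (E)-6-(tert-butyldiphenylsilyloxy)-4-methylhex-4-enal; 5 nitromethane
Product: 7 (1E,5E)-7-(tert-butyldiphenylsilyloxy)-5-methyl-1-nitrohepta-1,5-diene, via nitro alcohol 6 (not isolated)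
Conditions: MeNO2, Et3N (cat.), rt; then MsCl, Et3N, CH2Cl2, 0 °C
Reagents that add atoms: none
Why: Henry addition followed by mesylation and E1cB elimination gives the thermodynamically favoured (E)-nitroalkene.

Step 4
Reactants: 7 (1E,5E)-nitroalkene; 8 propanal
Product: 9 (2S,3S,6E)-8-(tert-butyldiphenylsilyloxy)-2,6-dimethyl-3-(nitromethyl)oct-6-enal
Conditions: (R)-α,α-diphenylprolinol trimethylsilyl ether (10 mol%), 4-nitrophenol (10 mol%), toluene, 0 °C to rt
Reagents that add atoms: none
Why: Enamine-catalysed asymmetric Michael addition of an aldehyde to a nitroalkene; the diarylsilyloxymethyl group of the (R)-catalyst shields one enamine face and the synclinal transition state sets C9 (C3 of this chain, the S sense needed) together with a syn C10 centre that is erased in step 6.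

Step 5
Reactants: 9 γ-nitro aldehyde; 10 (triphenylphosphoranylidene)acetaldehyde
Product: 11 (2E,5S,8E)-10-(tert-butyldiphenylsilyloxy)-4,8-dimethyl-5-(nitromethyl)deca-2,8-dienal
Conditions: toluene, 50 °C
Reagents that add atoms: none
Why: Wittig olefination with a stabilised ylide gives the (E)-enal; the ylide is too weakly basic to deprotonate the nitro group, and C9 (β to the carbonyl) cannot epimerise.

Step 6
Reactants: 11 (2E)-enal
Product: 12 (1E,3E,5S,8E)-1-(tert-butyldimethylsilyloxy)-10-(tert-butyldiphenylsilyloxy)-4,8-dimethyl-5-(nitromethyl)deca-1,3,8-triene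
Conditions: TBSOTf (1.05 equiv), Et3N, CH2Cl2, -78 to -40 °C; cold aq. NaHCO3 quench
Reagents that add atoms: tert-butyldimethylsilyl trifluoromethanesulfonate, CC(C)(C)[Si](C)(C)OS(=O)(=O)C(F)(F)F
Why: Soft enolisation by γ-deprotonation of the O-silylated s-trans enal should give the (1E)-enol ether, with the methyl group inside and the branched C9 outside at C10=C1 to minimise allylic strain, so both C10 epimers of 11 converge on one diene; at -78 °C the aldehyde oxygen should be silylated much faster than the nitro group.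

Step 7
Reactants: 12 silyl dienol ether; 13 acrolein
Product: 14 (5S,6E,8E)-9-(tert-butyldimethylsilyloxy)-5-[(3E)-5-(tert-butyldiphenylsilyloxy)-3-methylpent-3-enyl]-6-methyl-4-nitronona-6,8-dienal (C4 epimers)
Conditions: DBU (10 mol%), MeCN, -20 to 0 °C
Reagents that add atoms: none
Why: Base-catalysed nitro-Michael addition of the primary nitronate to acrolein builds C8–C7; branching at C9 should suppress a second addition, and the new C8 centre is left as a mixture because it becomes a ketone.

Step 8
Reactants: 15 (diethoxyphosphoryl)acetic acid; 16 (S)-4-benzyl-1,3-oxazolidin-2-one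
Product: 18 (S)-4-benzyl-3-[(diethoxyphosphoryl)acetyl]oxazolidin-2-one, via mixed anhydride 17 (not isolated)
Conditions: t-BuCOCl, Et3N, THF, -20 °C; then 16, LiCl, rt
Reagents that add atoms: none
Why: N-acylation of the oxazolidinone through the mixed pivalic anhydride, assisted by LiCl, is a standard route to acyl oxazolidinones.

Step 9
Reactants: 14 aldehyde; 18 phosphonate
Product: 19 (S)-4-benzyl-3-[(2E)-enoyl]oxazolidin-2-one triene (the enoyl chain is 14 extended by C4=C5 and C19)
Conditions: LiCl, i-Pr2NEt, MeCN, 0 °C to rt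
Reagents that add atoms: none
Why: Horner–Wadsworth–Emmons olefination under mild LiCl/amine conditions gives the (E)-enoyl imide and leaves the silyl dienol ether intact.

Step 10
Reactants: 19 triene imide
Product: 20 trans-fused octalin cycloadduct (3-OTBS and 4-acyl cis to each other and to H-5; H-5 trans to the C10 methyl; C9 side chain cis to the C10 methyl; 8-nitro epimers)
Conditions: Me2AlCl (2.5 equiv), CH2Cl2, -30 to 0 °C; aq. HCl quench
Reagents that add atoms: none
Why: Me2AlCl chelates the two imide carbonyls (s-cis enoyl) and lowers the LUMO of C4=C5, and the 1-silyloxy diene C3=C2–C1=C10 adds in a concerted, asynchronous [4+2] cycloaddition; the closest known reaction type is the Lewis-acid-promoted intramolecular Diels–Alder reaction of (E)-trienoyl oxazolidinones (type-one cyclisation of a 1,7,9-decatriene). Ring A is closed as the cyclohexene of the cycloaddition (endo, boat-like), and ring B is closed by the same C5–C10 bond across the tether C6–C9 in a chair-like, anti arrangement that gives the trans ring fusion. C3 and C4 follow from the endo placement of the chelated imide under the (1E)-enol ether, which puts OTBS and the acyl group cis; C5 follows from the (E)-dienophile and the anti tether, which put H-5 cis to the acyl group and trans to the C10 methyl. C10 follows from the (3E)-diene geometry (methyl inside, C9 outside); its face is chosen by the equatorial side chain on C9 and, in the same sense, by the benzyl group of the (S)-auxiliary, which blocks the other face of the chelated dienophile. The selectivity needed is endo/anti addition against the syn (cis-fused) mode that the axial angular methyl otherwise favours; the bidentate chelate and the donor-substituted diene should secure the endo preference, and the auxiliary makes the facial outcome independent of the C8 configuration.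

Step 11
Reactants: 20 cycloadduct
Product: 22 methyl ester C8 ketone, via sodium nitronate 21 (not isolated)
Conditions: NaOMe, MeOH/THF, 0 °C; then TiCl3 (aq), NH4OAc, rt
Reagents that add atoms: sodium methoxide, [Na+].[O-]C; water, O
Why: Methoxide transesterifies the imide (releasing the auxiliary) and forms the nitronate, which the buffered TiCl3 reductive Nef reaction converts through the imine into the C8 ketone; C9 keeps its side chain equatorial, the stable configuration next to the ketone.

Step 12
Reactants: 22 keto ester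
Product: 23 C8 enol triflate with the 7,8-alkene
Conditions: KN(SiMe3)2, THF, -78 °C; then PhNTf2
Reagents that add atoms: N-phenylbis(trifluoromethanesulfonimide), FC(F)(F)S(=O)(=O)N(c1ccccc1)S(=O)(=O)C(F)(F)F
Why: Kinetic enolisation should occur at the C7 methylene (H-9 is tertiary and flanked by the quaternary C10; the tertiary ester α-H is slower still), and O-triflation fixes the 7,8-regiochemistry.

Step 13
Reactants: 23 enol triflate
Product: 24 8-methyl-7-ene (C17 installed)
Conditions: Me2CuLi (from CuI and MeLi), THF, -20 °C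
Reagents that add atoms: lithium dimethylcuprate, [Li+].C[Cu-]C
Why: Coupling of an alkenyl triflate with a lithium dialkylcuprate replaces OTf by methyl without moving the alkene; the ester and the silyl ethers are inert.

Step 14
Reactants: 24 bis-silyl ether
Product: 25 allylic alcohol (3-OH, 1,2-alkene)
Conditions: HF·pyridine, pyridine, THF, 0 °C to rt
Reagents that add atoms: none
Why: Buffered HF should remove the secondary TBS ether much faster than the primary TBDPS ether.

Step 15
Reactants: 25 allylic alcohol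
Product: 26 1-en-3-one β-keto ester
Conditions: Dess–Martin periodinane, CH2Cl2, rt
Reagents that add atoms: none
Why: Dess–Martin oxidation of the allylic alcohol gives the enone, whose C4–H now lies between ketone and ester.

Step 16
Reactants: 26 β-keto ester
Product: 27 4-methyl-4-carbomethoxy enone (methyl equatorial, ester axial)
Conditions: MeI, K2CO3, acetone, rt
Reagents that add atoms: iodomethane, CI
Why: C-alkylation of the β-keto ester enolate; methyl iodide approaches C4 from the face opposite the angular C10 methyl (the syn-axial face is blocked), the established course for 3-oxo-4-carboalkoxy-10-methyldecalins, so C18 ends equatorial and C19 axial.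

Step 17
Reactants: 27 enone
Product: 28 saturated 3-keto ester
Conditions: H2 (1 atm), RhCl(PPh3)3 (5 mol%), toluene, rt
Reagents that add atoms: none
Why: Homogeneous hydrogenation with RhCl(PPh3)3 reduces the disubstituted conjugated 1,2-alkene and should leave the trisubstituted 7,8- and 13,14-alkenes, as with steroidal 1-en-3-ones.

Step 18
Reactants: 28 keto ester
Product: 30 3,19-diol (axial 3-OH), via hydroxy ester 29 (not isolated)
Conditions: LiBH(s-Bu)3, THF, -78 °C; then LiAlH4, -78 to 0 °C
Reagents that add atoms: none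
Why: The bulky trialkylborohydride should attack the C3 ketone from the equatorial direction and give the axial alcohol (as with 4,4-disubstituted 3-ketones), and LiAlH4 then reduces the hindered axial ester to the C19 carbinol.

Step 19
Reactants: 30 diol
Product: 31 19-acetate
Conditions: Ac2O (1.1 equiv), pyridine, CH2Cl2, 0 °C
Reagents that add atoms: acetic anhydride, CC(=O)OC(C)=O
Why: The primary C19 hydroxyl is acylated much faster than the axial secondary C3 hydroxyl next to the quaternary C4.

Step 20
Reactants: 31 silyl ether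
Product: 32 C15 allylic alcohol
Conditions: Bu4NF, AcOH, THF, 0 °C to rt
Reagents that add atoms: none
Why: Acetic-acid-buffered fluoride cleaves the silyl ether while the acetate survives; migration of the acetyl group to O3 is disfavoured because O3 and C19 are trans-diaxial.

Step 21
Reactants: 32 allylic alcohol
Product: 34 target acid, via enal 33 (not isolated)
Conditions: TEMPO (cat.), PhI(OAc)2, CH2Cl2, rt; then NaClO2, NaH2PO4, 2-methyl-2-butene, t-BuOH/H2O, rt
Reagents that add atoms: sodium chlorite, [Na+].[O-]Cl=O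
Why: The oxoammonium oxidation takes the primary allylic alcohol in preference to the hindered secondary C3–OH, and the Pinnick oxidation converts the enal into the acid without E/Z isomerisation while 2-methyl-2-butene traps HOCl.

**Compound list**

1 | geraniol | CC(C)=CCC/C(C)=C/CO | starting material
2 | geranyl tert-butyldiphenylsilyl ether | CC(C)=CCC/C(C)=C/CO[Si](c1ccccc1)(c1ccccc1)C(C)(C)C | intermediate
3 | 6,7-epoxide of 2 (racemic) | CC1(C)OC1CC/C(C)=C/CO[Si](c1ccccc1)(c1ccccc1)C(C)(C)C | intermediate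
4 | (E)-6-(tert-butyldiphenylsilyloxy)-4-methylhex-4-enal | O=CCC/C(C)=C/CO[Si](c1ccccc1)(c1ccccc1)C(C)(C)C | intermediate
5 | nitromethane | C[N+](=O)[O-] | starting material
6 | (E)-7-(tert-butyldiphenylsilyloxy)-5-methyl-1-nitrohept-5-en-2-ol (racemic) | [O-][N+](=O)CC(O)CC/C(C)=C/CO[Si](c1ccccc1)(c1ccccc1)C(C)(C)C | intermediate
7 | (1E,5E)-7-(tert-butyldiphenylsilyloxy)-5-methyl-1-nitrohepta-1,5-diene | [O-][N+](=O)/C=C/CC/C(C)=C/CO[Si](c1ccccc1)(c1ccccc1)C(C)(C)C | intermediate
8 | propanal | CCC=O | starting material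
9 | (2S,3S,6E)-8-(tert-butyldiphenylsilyloxy)-2,6-dimethyl-3-(nitromethyl)oct-6-enal | [O-][N+](=O)C[C@@H](CC/C(C)=C/CO[Si](c1ccccc1)(c1ccccc1)C(C)(C)C)[C@H](C)C=O | intermediate
10 | (triphenylphosphoranylidene)acetaldehyde | O=CC=P(c1ccccc1)(c1ccccc1)c1ccccc1 | starting material
11 | (2E,5S,8E)-10-(tert-butyldiphenylsilyloxy)-4,8-dimethyl-5-(nitromethyl)deca-2,8-dienal (C4 drawn syn; either epimer serves) | [O-][N+](=O)C[C@@H](CC/C(C)=C/CO[Si](c1ccccc1)(c1ccccc1)C(C)(C)C)[C@H](C)/C=C/C=O | intermediate
12 | (1E,3E,5S,8E)-1-(tert-butyldimethylsilyloxy)-10-(tert-butyldiphenylsilyloxy)-4,8-dimethyl-5-(nitromethyl)deca-1,3,8-triene | [O-][N+](=O)C[C@@H](CC/C(C)=C/CO[Si](c1ccccc1)(c1ccccc1)C(C)(C)C)/C(C)=C/C=C/O[Si](C)(C)C(C)(C)C | intermediate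
13 | acrolein | C=CC=O | starting material
14 | (5S,6E,8E)-9-(tert-butyldimethylsilyloxy)-5-[(3E)-5-(tert-butyldiphenylsilyloxy)-3-methylpent-3-enyl]-6-methyl-4-nitronona-6,8-dienal (C4 epimers) | O=CCCC([N+](=O)[O-])[C@@H](CC/C(C)=C/CO[Si](c1ccccc1)(c1ccccc1)C(C)(C)C)/C(C)=C/C=C/O[Si](C)(C)C(C)(C)C | intermediate
15 | (diethoxyphosphoryl)acetic acid | CCOP(=O)(CC(=O)O)OCC | starting material
16 | (S)-4-benzyl-1,3-oxazolidin-2-one | O=C1OC[C@H](Cc2ccccc2)N1 | starting material
17 | mixed pivalic (diethoxyphosphoryl)acetic anhydride | CCOP(=O)(CC(=O)OC(=O)C(C)(C)C)OCC | intermediate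
18 | (S)-4-benzyl-3-[(diethoxyphosphoryl)acetyl]oxazolidin-2-one | CCOP(=O)(CC(=O)N1[C@@H](Cc2ccccc2)COC1=O)OCC | intermediate
19 | (S)-4-benzyl-3-[(2E,7S,8E,10E)-11-(tert-butyldimethylsilyloxy)-7-[(3E)-5-(tert-butyldiphenylsilyloxy)-3-methylpent-3-enyl]-8-methyl-6-nitroundeca-2,8,10-trienoyl]oxazolidin-2-one (C6 epimers) | O=C1OC[C@H](Cc2ccccc2)N1C(=O)/C=C/CCC([N+](=O)[O-])[C@@H](CC/C(C)=C/CO[Si](c3ccccc3)(c3ccccc3)C(C)(C)C)/C(C)=C/C=C/O[Si](C)(C)C(C)(C)C | intermediate
20 | cycloadduct: trans-fused 1-ene with 3-OTBS, 4-(oxazolidinone-carbonyl) cis to 3-O and H-5, 8-nitro (epimers), side chain on C9 cis to the C10 methyl | O=C1OC[C@H](Cc2ccccc2)N1C(=O)[C@@H]3[C@H]4CCC([N+](=O)[O-])[C@@H](CC/C(C)=C/CO[Si](c5ccccc5)(c5ccccc5)C(C)(C)C)[C@]4(C)C=C[C@@H]3O[Si](C)(C)C(C)(C)C | intermediate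
21 | sodium nitronate of the methyl ester | [Na+].COC(=O)[C@@H]1[C@H]2CCC(=[N+]([O-])[O-])[C@@H](CC/C(C)=C/CO[Si](c3ccccc3)(c3ccccc3)C(C)(C)C)[C@]2(C)C=C[C@@H]1O[Si](C)(C)C(C)(C)C | intermediate
22 | methyl ester 8-ketone (1-ene, 3-OTBS) | COC(=O)[C@@H]1[C@H]2CCC(=O)[C@@H](CC/C(C)=C/CO[Si](c3ccccc3)(c3ccccc3)C(C)(C)C)[C@]2(C)C=C[C@@H]1O[Si](C)(C)C(C)(C)C | intermediate
23 | 8-trifloxy-1,7-diene ester | COC(=O)[C@@H]1[C@H]2CC=C(OS(=O)(=O)C(F)(F)F)[C@@H](CC/C(C)=C/CO[Si](c3ccccc3)(c3ccccc3)C(C)(C)C)[C@]2(C)C=C[C@@H]1O[Si](C)(C)C(C)(C)C | intermediate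
24 | 8-methyl-1,7-diene ester (3-OTBS) | COC(=O)[C@@H]1[C@H]2CC=C(C)[C@@H](CC/C(C)=C/CO[Si](c3ccccc3)(c3ccccc3)C(C)(C)C)[C@]2(C)C=C[C@@H]1O[Si](C)(C)C(C)(C)C | intermediate
25 | 3-hydroxy-1,7-diene ester | COC(=O)[C@@H]1[C@H]2CC=C(C)[C@@H](CC/C(C)=C/CO[Si](c3ccccc3)(c3ccccc3)C(C)(C)C)[C@]2(C)C=C[C@@H]1O | intermediate
26 | 3-oxo-1,7-diene β-keto ester (C4–H) | COC(=O)[C@@H]1[C@H]2CC=C(C)[C@@H](CC/C(C)=C/CO[Si](c3ccccc3)(c3ccccc3)C(C)(C)C)[C@]2(C)C=CC1=O | intermediate
27 | 4-methyl-3-oxo-1,7-diene ester (C18 equatorial, ester axial) | COC(=O)[C@@]1(C)[C@H]2CC=C(C)[C@@H](CC/C(C)=C/CO[Si](c3ccccc3)(c3ccccc3)C(C)(C)C)[C@]2(C)C=CC1=O | intermediate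
28 | 4-methyl-3-oxo-7-ene ester | COC(=O)[C@@]1(C)[C@H]2CC=C(C)[C@@H](CC/C(C)=C/CO[Si](c3ccccc3)(c3ccccc3)C(C)(C)C)[C@]2(C)CCC1=O | intermediate
29 | axial 3-hydroxy ester | COC(=O)[C@@]1(C)[C@H]2CC=C(C)[C@@H](CC/C(C)=C/CO[Si](c3ccccc3)(c3ccccc3)C(C)(C)C)[C@]2(C)CC[C@@H]1O | intermediate
30 | 3,19-diol, 15-O-TBDPS | OC[C@@]1(C)[C@H]2CC=C(C)[C@@H](CC/C(C)=C/CO[Si](c3ccccc3)(c3ccccc3)C(C)(C)C)[C@]2(C)CC[C@@H]1O | intermediate
31 | 19-acetate, 15-O-TBDPS | CC(=O)OC[C@@]1(C)[C@H]2CC=C(C)[C@@H](CC/C(C)=C/CO[Si](c3ccccc3)(c3ccccc3)C(C)(C)C)[C@]2(C)CC[C@@H]1O | intermediate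
32 | 19-acetoxy-3,15-diol | CC(=O)OC[C@@]1(C)[C@H]2CC=C(C)[C@@H](CC/C(C)=C/CO)[C@]2(C)CC[C@@H]1O | intermediate
33 | 19-acetoxy-3-hydroxy-15-al | CC(=O)OC[C@@]1(C)[C@H]2CC=C(C)[C@@H](CC/C(C)=C/C=O)[C@]2(C)CC[C@@H]1O | intermediate
34 | CNP0325522.1 | CC(=O)OC[C@@]1(C)[C@H]2CC=C(C)[C@@H](CC/C(C)=C/C(=O)O)[C@]2(C)CC[C@@H]1O | target

**Step count**

Total steps: 21. Longest linear sequence: 20 (steps 1–7 and 9–21 from geraniol; step 8 is the side branch).

**Steps most likely to fail, with fallbacks**

Step 10. The Lewis acid may cleave or protonate the silyl dienol ether before cycloaddition, or the syn (cis-fused) mode may compete because the angular methyl must go axial on the forming ring B. The fallback is a catalyst-controlled cycloaddition of the corresponding enal. It sets out from aldehyde 14: Wittig reaction with ylide 10 gives the trienal F1. A triflimide-activated chiral oxazaborolidine (the antipode matched to C9, chosen in a pilot run) should promote the endo intramolecular Diels–Alder reaction at -78 °C to the aldehyde cycloadduct F2. Pinnick oxidation gives the acid F3, and trimethylsilyldiazomethane gives the methyl ester F4. NaOMe and then buffered TiCl3 (F4 entering as nitronate 21) bring the route back at ketone 22.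

Step 7. Acrolein may polymerise, add twice to the primary nitro group, or attack the silyloxy diene. The fallback makes the C7–C8 bond at the ester oxidation level. It sets out from 12: methyl acrylate with catalytic DBU gives the nitro ester F5, and partial reduction with i-Bu2AlH in CH2Cl2 at -78 °C comes back at aldehyde 14.

Step 18. Hydride may add to the C3 ketone with poor facial selectivity and give the equatorial 3-epimer. The fallback delivers hydride intramolecularly from O19. It sets out from 28: LiAlH4 gives the 3-epimeric diol F6 (equatorial alcohol expected to dominate), and Dess–Martin oxidation gives the keto aldehyde F7. NaBH4 (one equivalent, MeOH/CH2Cl2, -78 °C) reduces only the aldehyde to the hydroxy ketone F8. Me4NBH(OAc)3 in AcOH/MeCN at -20 °C then delivers hydride from the axial C19–O–B unit to the same face of the C3 carbonyl, which should give the axial alcohol and comes back at diol 30.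

Further compounds
F1 | step 10 | (2E)-trienal from 14 and 10 (enal dienophile, silyl dienol ether, C6 nitro epimers) | O=C/C=C/CCC([N+](=O)[O-])[C@@H](CC/C(C)=C/CO[Si](c1ccccc1)(c1ccccc1)C(C)(C)C)/C(C)=C/C=C/O[Si](C)(C)C(C)(C)C
F2 | step 10 | aldehyde cycloadduct (as 20 with CHO in place of the imide) | O=C[C@@H]1[C@H]2CCC([N+](=O)[O-])[C@@H](CC/C(C)=C/CO[Si](c3ccccc3)(c3ccccc3)C(C)(C)C)[C@]2(C)C=C[C@@H]1O[Si](C)(C)C(C)(C)C
F3 | step 10 | carboxylic acid from F2 | OC(=O)[C@@H]1[C@H]2CCC([N+](=O)[O-])[C@@H](CC/C(C)=C/CO[Si](c3ccccc3)(c3ccccc3)C(C)(C)C)[C@]2(C)C=C[C@@H]1O[Si](C)(C)C(C)(C)C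
F4 | step 10 | methyl ester of F3 (8-nitro) | COC(=O)[C@@H]1[C@H]2CCC([N+](=O)[O-])[C@@H](CC/C(C)=C/CO[Si](c3ccccc3)(c3ccccc3)C(C)(C)C)[C@]2(C)C=C[C@@H]1O[Si](C)(C)C(C)(C)C
F5 | step 7 | methyl 4-nitro ester from 12 and methyl acrylate | COC(=O)CCC([N+](=O)[O-])[C@@H](CC/C(C)=C/CO[Si](c1ccccc1)(c1ccccc1)C(C)(C)C)/C(C)=C/C=C/O[Si](C)(C)C(C)(C)C
F6 | step 18 | 3-epimer of diol 30 (equatorial 3-OH) | OC[C@@]1(C)[C@H]2CC=C(C)[C@@H](CC/C(C)=C/CO[Si](c3ccccc3)(c3ccccc3)C(C)(C)C)[C@]2(C)CC[C@H]1O
F7 | step 18 | 3-oxo-19-al | O=C[C@@]1(C)[C@H]2CC=C(C)[C@@H](CC/C(C)=C/CO[Si](c3ccccc3)(c3ccccc3)C(C)(C)C)[C@]2(C)CCC1=O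
F8 | step 18 | 19-hydroxy-3-ketone | OC[C@@]1(C)[C@H]2CC=C(C)[C@@H](CC/C(C)=C/CO[Si](c3ccccc3)(c3ccccc3)C(C)(C)C)[C@]2(C)CCC1=O
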